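# Tatanan B: design of an enantioselective total synthesis

## The problem

Atoms are numbered as in 7-ethyl-1,4-dimethoxy-8,10-dimethyl-9,11-bis(2,4,5-trimethoxyphenyl)spiro[5.5]undeca-1,4-dien-3-one. Ring A is the cross-conjugated dienone C1–C6, ring B is the cyclohexane C6–C11, and Ar is 2,4,5-trimethoxyphenyl.

Every carbon of ring B is a stereocentre, (6S,7R,8S,9S,10R,11R). C6 is quaternary and is stereogenic only because the two arms of ring A differ: C1 bears OMe and C5 bears H. In the chair of ring B the C7 ethyl, C9 aryl, C10 methyl and C11 aryl groups are equatorial and the C8 methyl group alone is axial. At C6 the C5–H arm is axial, syn to the C8 methyl group, and the C1–OMe arm is equatorial.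

C9, C10, C11 and C6 therefore lie where a chair-like ring closure would place them and can be controlled from within. The C7/C8 pair, with its contra-thermodynamic axial methyl group, must be set by reagents and must carry the absolute configuration. Ring B has no carbonyl group or heteroatom, so enolate, aldol or Michael logic would have to install functional groups and then erase them.

The feature that makes the key step possible is that ring B consists of three two-carbon pieces, C6–C7, C8–C9 and C10–C11, each taken from one arylpropane unit. Each bond between pieces (C7–C8, C9–C10, C11–C6) joins a benzylic carbon to a nucleophilic carbon. The benzylic carbons can carry a cation because their aryl rings have ortho and para methoxy groups. The nucleophilic carbon is the β-carbon of a propenylarene or, for C6, an ipso carbon that is para to the oxygen on C3 and ortho to the methoxy group on C1.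

The dienone re-opens or rearranges in strong acid. Its two enol ethers and the three electron-rich rings do not tolerate oxidants, electrophiles or forcing hydrogenation.

## Retrosynthesis

**17 to 13 and 1.** The bonds cut are C9–C10 and C11–C6, together with the O–CH3 bond of what was the para-methoxy group on C3.
- C11–C6 has to be the last bond made, because it creates the quaternary centre. Cutting it alone leaves the whole open chain to be built (Alternative 1).
- Cutting C9–C10 as well releases an intact commercial alkene, α-asarone 1.
- Cutting C7–C8 too (Alternative 3) would give away the only two centres that the ring cannot control.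
- The precursor 13 is acyclic, has two aryl groups and only two stereocentres that matter. The product has one more ring, a quaternary carbon and four more stereocentres.
- The forward reaction must pass in order through cation 14, cation 15 and oxocarbenium ion 16, and must stop after one alkene has been taken up.

**13 to 7 and 9.** The bond cut is C8–C9.
- C9 becomes planar in the key step, so its configuration in 13 is irrelevant. Any union that preserves C8 is acceptable.
- A boronic ester 7 and the racemic lithiated carbamate 10 (from 9) give 13 in one flask through 11 and 12.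
- The neighbouring choice, an aryllithium added to an α-methyl aldehyde, costs three more steps and passes through an epimerisable centre.
- The forward reaction must move C8 from boron to carbon with retention.

**7 to 2 and 4.** The bond cut is C7–C8.
- The 7,8-relationship of 17 is the one that methylation of an enolate next to the aryl-bearing carbon would have to create against the bias of the substrate.
- A stereospecific 1,2-metallate shift (through 5 and 6) is indifferent to that bias. C8 comes from the chiral carbenoid and C7 is retained.
- The precursor 2 has a single stereocentre.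

**2 to 1.** The bonds cut are the C7–B bond and one C–H bond of the ethyl CH2 group.
- Enantioselective hydroboration of 1 places hydride on the β-carbon, where the biogenetic proton would go, and boron on C7.
- Two of the three arylpropane units thus come from the same commercial alkene.
- The forward reaction must be benzylic-selective and enantioselective.

**4 from 3 and 9 from 8.** These are one-step derivatisations of commercial 2,4,6-triisopropylbenzoic acid 3 and 2,4,5-trimethoxybenzyl alcohol 8. Neither involves a stereocentre.

## Roads not taken

Alternative 1: the most obvious plan cuts C6–C7 alone and closes ring B last on a complete chain.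
- Forward key step: the open-chain para-phenol allylic carbonate A1 is ionised by zerovalent palladium (Pd2(dba)3, PPh3). The para carbon of the phenol attacks the π-allyl terminus (Tsuji–Trost-type dearomatisation) to give the 7-vinyl spirodienone A2. The vinyl group is then hydrogenated (RhCl(PPh3)3, H2).
- A1 already holds the four contiguous centres C8–C11 in an open chain, and each of them needs its own stereocontrolled operation.
- The key step forms one bond and sets only C6 and C7.
- One aryl ring must be carried as a differentiated phenol, and a reduction is needed beside the dienone.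
- The chosen plan sets four centres and two bonds in the step that introduces the last third of the carbon atoms.

Alternative 2: cut C6–C7 and C10–C11.
- Forward key step: a Diels–Alder reaction of the para-quinone methide A3 (dienophile C11=C6) with the diene A4 gives the cyclohexene A5.
- A5 retains a tetrasubstituted C8=C9 styrene bond between two stereocentres. This bond cannot be expected to be hydrogenated while the dienone survives.
- The trans relation of the C7 ethyl and C10 methyl groups requires an (E,Z)-diene with an inward substituent, whose s-cis conformer is strained.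
- Quinone methides tend to add nucleophilic dienes at the exocyclic carbon and rearomatise rather than cycloadd.
- The absolute configuration would need a catalyst of unknown type.
- The chosen plan leaves no unsaturation in ring B.

Alternative 3: cut all three bonds between the pieces.
- Forward key step: acid-induced trimerisation of 1 through the cation A6 under a chiral acid.
- It is the shortest route on paper. However, C7 and C8 would arise in an intermolecular step with no control element, and the axial C8 methyl group is not the favoured arrangement.
- The absolute configuration would rest on ion pairing with a flat, delocalised cation.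
- Nothing fixes the number of units that add.
- In the chosen plan the one intermolecular cation–alkene union is steered by a pre-set C8, and the chain is built so that the very next cation can close.

Key step: step 6

Assumption 1: the sense of induction of the copper hydride/(R)-DTBM-SEGPHOS catalyst on 1 is taken to be that known for (E)-β-methylstyrenes, which corresponds to (S)-2; if it is the reverse, the (S)-ligand is used.

Assumption 2: 13 is carried on as the mixture of its two carbinol epimers, because that carbon becomes planar in step 6.

## Steps

Step 1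
Reactants: 1 α-asarone, (E)-1,2,4-trimethoxy-5-(prop-1-en-1-yl)benzene
Product: 2 (S)-4,4,5,5-tetramethyl-2-[1-(2,4,5-trimethoxyphenyl)propyl]-1,3,2-dioxaborolane
Conditions: HBpin (1.2 equiv), CuCl (3 mol %), NaOt-Bu (6 mol %), (R)-DTBM-SEGPHOS (3 mol %), toluene, rt
Reagents that add atoms: pinacolborane, [H]B1OC(C)(C)C(C)(C)O1
Why: Copper hydride-catalysed hydroboration of a β-substituted vinylarene: the ligated hydride of monovalent copper adds with copper at the benzylic carbon and hydride at the β-carbon (the future CH2 of the ethyl group), and stereoretentive σ-bond metathesis with HBpin releases the benzylic boronic ester. The axially chiral bisphosphine sets C7, and the reaction type is established for (E)-β-methylstyrenes that carry ether groups.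

Step 2
Reactants: 3 2,4,6-triisopropylbenzoic acid
Product: 4 ethyl 2,4,6-triisopropylbenzoate
Conditions: EtI, K2CO3, DMF, 50 °C
Reagents that add atoms: iodoethane, CCI
Why: O-alkylation of the carboxylate (SN2), which avoids attack at the hindered carbonyl carbon; no stereocentre is formed.

Step 3
Reactants: 4 ethyl 2,4,6-triisopropylbenzoate; 2 (S)-4,4,5,5-tetramethyl-2-[1-(2,4,5-trimethoxyphenyl)propyl]-1,3,2-dioxaborolane
Product: 7 4,4,5,5-tetramethyl-2-[(2S,3R)-3-(2,4,5-trimethoxyphenyl)pentan-2-yl]-1,3,2-dioxaborolane, via lithiated benzoate 5 (not isolated), via boronate complex 6 (not isolated)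
Conditions: 4 (1.3 equiv), s-BuLi, (+)-sparteine, Et2O, −78 °C; then 2, −78 °C; then reflux
Reagents that add atoms: none
Why: Lithiation–borylation (1,2-metallate rearrangement): sparteine-mediated deprotonation gives the configurationally stable (R)-carbenoid 5, which adds to boron of 2 with retention to give 6. On warming C7 migrates with retention and displaces the antiperiplanar benzoate with inversion at C8. Both centres are fixed by reagent control and stereospecificity, so the 7,8-relationship does not depend on substrate bias.

Step 4
Reactants: 8 (2,4,5-trimethoxyphenyl)methanol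
Product: 9 2,4,5-trimethoxybenzyl N,N-diisopropylcarbamate
Conditions: NaH, i-Pr2NCOCl, THF, 0 °C to rt
Reagents that add atoms: N,N-diisopropylcarbamoyl chloride, CC(C)N(C(C)C)C(=O)Cl
Why: O-carbamoylation of the alkoxide; the carbamate serves in step 5 both as the directing group for benzylic lithiation and as the leaving group.

Step 5
Reactants: 9 2,4,5-trimethoxybenzyl N,N-diisopropylcarbamate; 7 4,4,5,5-tetramethyl-2-[(2S,3R)-3-(2,4,5-trimethoxyphenyl)pentan-2-yl]-1,3,2-dioxaborolane
Product: 13 (2S,3R)-2-methyl-1,3-bis(2,4,5-trimethoxyphenyl)pentan-1-ol (both carbinol epimers), via lithiated carbamate 10 (not isolated), via boronate complex 11 (not isolated), via benzylic boronic ester 12 (not isolated)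
Conditions: 9 (1.3 equiv), s-BuLi, TMEDA, Et2O, −78 °C; then 7, −78 °C to rt; then H2O2, NaOH, THF, 0 °C
Reagents that add atoms: hydrogen peroxide, OO
Why: Second lithiation–borylation, now with the racemic benzylic carbenoid 10: in 11 the secondary carbon C8 migrates with retention and expels the carbamate to give 12, whose C–B bond is oxidised with retention in the same flask. C9 needs no control because step 6 erases it. Product 13 ionises easily and is to be purified on base-washed silica.

Step 6
Reactants: 13 (2S,3R)-2-methyl-1,3-bis(2,4,5-trimethoxyphenyl)pentan-1-ol; 1 α-asarone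
Product: 17 tatanan B, via C9 benzylic cation 14 (not isolated), via C11 benzylic cation 15 (not isolated), via spirocyclic oxocarbenium ion 16 (not isolated)
Conditions: 1 (3 equiv), HNTf2 (5 mol %), (CF3)2CHOH–CH2Cl2 (1:4), slow addition of 13, −40 to 0 °C; then aq NaHCO3
Reagents that add atoms: none
Why: Proposed new method: the acid ionises 13 to the planar benzylic cation 14, the β-carbon of the propenyl group of 1 adds to C9 to give the benzylic cation 15, the ipso carbon C6 of the aryl ring on C7 closes on C11 to give the O-methyl oxocarbenium ion 16, and the water released in the ionisation attacks C3 and expels methanol, so that the net change is 13 + 1 = 17 + MeOH and the acid is returned. The closest known reaction types are the SN1 substitution of α-branched benzylic alcohols by π-nucleophiles, the formal [3+2] annulation of benzylic cations and styrenes to indanes, and the ipso-Friedel–Crafts dearomatisation of para-methoxyaryl groups with loss of the O-methyl group; what is new is their union in an intermolecular [4+2] annulation that stops a cationic chain growth after one alkene. Ring B, the only ring closed, forms by a 6-exo-trig attack of the arene π-system on C11 through a chair. C9 is controlled by C8: 1,3-allylic strain holds the C8–H bond in the plane of 14 next to the aryl ring, and 1 attacks the face that shows the C8 methyl group, opposite the large C7 branch, which is the 8,9-cis arrangement of 17. C10 is controlled by the axial C8 methyl group: the C10 epimer of 15 could close only with two syn-axial methyl groups, so it is expected to lose the C10 proton and regain it until the epimer with an equatorial methyl group closes (Curtin–Hammett selection). C11 takes its aryl group equatorial in the same chair, and C6 is fixed by the rotamer of the attacking ring in which the small C5–H edge, not the C1–OMe edge, points under ring B toward the axial C8 methyl group. The step needs 14 to meet 1 before it closes on the ortho C–H carbon of its own aryl ring, and 15 to close on C6 before it meets a second 1 or the ortho C–H carbon of the C9 aryl ring. Both are secured by the substrate: C6 is activated by a para and an ortho methoxy group and is reached by a 6-exo chair, whereas each ortho C–H carbon is activated by one methoxy group only and is reached by a strained 5-endo closure; excess 1, low temperature and a non-nucleophilic ionising medium support this order of rates.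

## Compound list

1 | α-asarone, (E)-1,2,4-trimethoxy-5-(prop-1-en-1-yl)benzene | C/C=C/c1cc(OC)c(OC)cc1OC | starting material
2 | (S)-4,4,5,5-tetramethyl-2-[1-(2,4,5-trimethoxyphenyl)propyl]-1,3,2-dioxaborolane | CC[C@@H](c1cc(OC)c(OC)cc1OC)B1OC(C)(C)C(C)(C)O1 | intermediate
3 | 2,4,6-triisopropylbenzoic acid | CC(C)c1cc(C(C)C)c(C(=O)O)c(C(C)C)c1 | starting material
4 | ethyl 2,4,6-triisopropylbenzoate | CCOC(=O)c1c(C(C)C)cc(C(C)C)cc1C(C)C | intermediate
5 | (R)-1-lithioethyl 2,4,6-triisopropylbenzoate (as its (+)-sparteine complex) | C[C@@H]([Li])OC(=O)c1c(C(C)C)cc(C(C)C)cc1C(C)C | intermediate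
6 | lithium boronate complex formed from 5 and 2 | CC[C@@H](c1cc(OC)c(OC)cc1OC)[B-]1(OC(C)(C)C(C)(C)O1)[C@H](C)OC(=O)c1c(C(C)C)cc(C(C)C)cc1C(C)C.[Li+] | intermediate
7 | 4,4,5,5-tetramethyl-2-[(2S,3R)-3-(2,4,5-trimethoxyphenyl)pentan-2-yl]-1,3,2-dioxaborolane | CC[C@@H](c1cc(OC)c(OC)cc1OC)[C@H](C)B1OC(C)(C)C(C)(C)O1 | intermediate
8 | (2,4,5-trimethoxyphenyl)methanol | OCc1cc(OC)c(OC)cc1OC | starting material
9 | 2,4,5-trimethoxybenzyl N,N-diisopropylcarbamate | CC(C)N(C(C)C)C(=O)OCc1cc(OC)c(OC)cc1OC | intermediate
10 | α-lithio-2,4,5-trimethoxybenzyl N,N-diisopropylcarbamate (racemic, TMEDA complex) | CC(C)N(C(C)C)C(=O)OC([Li])c1cc(OC)c(OC)cc1OC | intermediate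
11 | lithium boronate complex formed from 10 and 7 | CC[C@@H](c1cc(OC)c(OC)cc1OC)[C@H](C)[B-]1(OC(C)(C)C(C)(C)O1)C(OC(=O)N(C(C)C)C(C)C)c1cc(OC)c(OC)cc1OC.[Li+] | intermediate
12 | 2-[(2R,3R)-2-methyl-1,3-bis(2,4,5-trimethoxyphenyl)pentyl]-4,4,5,5-tetramethyl-1,3,2-dioxaborolane (both epimers at the boron-bearing carbon) | CC[C@@H](c1cc(OC)c(OC)cc1OC)[C@H](C)C(B1OC(C)(C)C(C)(C)O1)c1cc(OC)c(OC)cc1OC | intermediate
13 | (2S,3R)-2-methyl-1,3-bis(2,4,5-trimethoxyphenyl)pentan-1-ol (both carbinol epimers) | CC[C@@H](c1cc(OC)c(OC)cc1OC)[C@H](C)C(O)c1cc(OC)c(OC)cc1OC | intermediate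
14 | C9 benzylic cation, (2R,3R)-2-methyl-1,3-bis(2,4,5-trimethoxyphenyl)pentan-1-ylium | CC[C@@H](c1cc(OC)c(OC)cc1OC)[C@H](C)[CH+]c1cc(OC)c(OC)cc1OC | intermediate
15 | C11 benzylic cation, 2,4-dimethyl-1,3,5-tris(2,4,5-trimethoxyphenyl)heptan-1-ylium with the C7–C10 configuration of 17 | CC[C@@H](c1cc(OC)c(OC)cc1OC)[C@H](C)[C@H](c1cc(OC)c(OC)cc1OC)[C@@H](C)[CH+]c1cc(OC)c(OC)cc1OC | intermediate
16 | spirocyclic O-methyl oxocarbenium ion (17 methylated on the C3 oxygen) | CC[C@@H]1[C@H](C)[C@H](c2cc(OC)c(OC)cc2OC)[C@@H](C)[C@H](c2cc(OC)c(OC)cc2OC)[C@]12C=C(OC)C(=[O+]C)C=C2OC | intermediate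
17 | tatanan B, (6S,7R,8S,9S,10R,11R)-7-ethyl-1,4-dimethoxy-8,10-dimethyl-9,11-bis(2,4,5-trimethoxyphenyl)spiro[5.5]undeca-1,4-dien-3-one | CC[C@@H]1[C@H](C)[C@H](c2cc(OC)c(OC)cc2OC)[C@@H](C)[C@H](c2cc(OC)c(OC)cc2OC)[C@]12C=C(OC)C(=O)C=C2OC | target

## Step count and least certain steps

Total step count: 6. Longest linear sequence: 4 (steps 1, 3, 5, 6). Steps 2 and 4 are one-step side branches.

**Step 6 (key step, new method).** The order of rates may not hold.
- Cation 14 may close on the ortho C–H carbon of its own aryl ring before 1 arrives.
- Cation 15 may add a further molecule of 1, or take a hydride from C7 through a six-membered transition state, because its closure is slowed by the syn-axial contact of the C8 methyl group with the incoming ring.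
- Loss and regain of the C8 proton in 14 would erode C8 by the same process that is meant to correct C10.
- The acid may condense 1 with itself.
- Water may attack 16 at C1 instead of C3.
- Prolonged contact with acid may re-open 17 at C6–C11.

The fallback is stepwise and uses known reactions. It sets out from 13 and comes back to the route at 15.
- 1-(2,4,5-Trimethoxyphenyl)propan-1-one F1 is converted (TMSOTf, Et3N) into its (Z)-trimethylsilyl enol ether F2.
- F2 replaces 1 in an SN1 substitution of 13 (Bi(OTf)3 cat., MeNO2–CH2Cl2, −20 °C). This gives 2,4-dimethyl-1,3,5-tris(2,4,5-trimethoxyphenyl)heptan-1-one F3.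
- The silyl enol ether is a much stronger nucleophile than 1, so self-closure and proton loss of 14 are outrun. The same allylic-strain model sets C9, and C10 lies α to the ketone and can be equilibrated with base.
- NaBH4 gives the benzylic alcohol F4.
- Catalytic acid in (CF3)2CHOH then ionises F4 to 15 with no polymerisable alkene present. The intramolecular ipso-Friedel–Crafts dearomatisation leads through 16 to 17.

**Step 5.** Two things may go wrong. s-BuLi may deprotonate 9 on the ring between the two methoxy groups instead of at the benzylic carbon. The stabilised carbanion 10 may also add slowly or reversibly to the hindered, α-branched secondary boronic ester 7. The fallback sets out from 7 and comes back at 13.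
- Matteson homologation with chloromethyllithium (BrCH2Cl, n-BuLi, −78 °C) gives 2-[(2R,3R)-2-methyl-3-(2,4,5-trimethoxyphenyl)pentyl]-4,4,5,5-tetramethyl-1,3,2-dioxaborolane F5.
- Oxidation (H2O2, NaOH) gives (2S,3R)-2-methyl-3-(2,4,5-trimethoxyphenyl)pentan-1-ol F6.
- Dess–Martin periodinane gives (2S,3R)-2-methyl-3-(2,4,5-trimethoxyphenyl)pentanal F7.
- The aryllithium made from 1-bromo-2,4,5-trimethoxybenzene F8 and n-BuLi adds at −78 °C to give 13.

**Step 3.** Boronate formation between 5 and the hindered, electron-rich benzylic boronic ester 2 may be slow or reversible. This would let the carbenoid decompose and would lower the stereochemical fidelity at C8. The fallback reverses the roles so that the boron partner is unhindered. It sets out from 2 and comes back at 7.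
- Matteson homologation of 2 with chloromethyllithium gives (S)-4,4,5,5-tetramethyl-2-[2-(2,4,5-trimethoxyphenyl)butyl]-1,3,2-dioxaborolane F9.
- Oxidation gives (S)-2-(2,4,5-trimethoxyphenyl)butan-1-ol F10.
- Carbamoylation as in step 4 gives (S)-2-(2,4,5-trimethoxyphenyl)butyl N,N-diisopropylcarbamate F11.
- Deprotonation with s-BuLi/(−)-sparteine, addition of methylboronic acid pinacol ester F12 and warming cause the methyl group to migrate with inversion at C8 and give 7.

**Step 1.** Hydrocupration is slowed by electron-rich, ortho-substituted aryl groups. Conversion may therefore be poor and the enantioselectivity lower than for simple β-methylstyrenes. A small enantiomeric impurity would appear after step 3 as a separable diastereomer. The fallback makes the C7–aryl bond instead of the C7–B bond. It sets out from 3 and comes back at 2.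
- Alkylation of 3 with 1-iodopropane as in step 2 gives propyl 2,4,6-triisopropylbenzoate F13.
- F13 is lithiated with s-BuLi/(+)-sparteine and treated with 4,4,5,5-tetramethyl-2-(2,4,5-trimethoxyphenyl)-1,3,2-dioxaborolane F14.
- Migration of the electron-rich aryl group with inversion gives 2.

## Further compounds

F1 | step 6 | 1-(2,4,5-trimethoxyphenyl)propan-1-one | CCC(=O)c1cc(OC)c(OC)cc1OC
F2 | step 6 | (Z)-trimethyl{[1-(2,4,5-trimethoxyphenyl)prop-1-en-1-yl]oxy}silane | C/C=C(\O[Si](C)(C)C)c1cc(OC)c(OC)cc1OC
F3 | step 6 | 2,4-dimethyl-1,3,5-tris(2,4,5-trimethoxyphenyl)heptan-1-one with the C7–C10 configuration of 17 | CC[C@@H](c1cc(OC)c(OC)cc1OC)[C@H](C)[C@H](c1cc(OC)c(OC)cc1OC)[C@@H](C)C(=O)c1cc(OC)c(OC)cc1OC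
F4 | step 6 | 2,4-dimethyl-1,3,5-tris(2,4,5-trimethoxyphenyl)heptan-1-ol with the C7–C10 configuration of 17 (both carbinol epimers) | CC[C@@H](c1cc(OC)c(OC)cc1OC)[C@H](C)[C@H](c1cc(OC)c(OC)cc1OC)[C@@H](C)C(O)c1cc(OC)c(OC)cc1OC
F5 | step 5 | 2-[(2R,3R)-2-methyl-3-(2,4,5-trimethoxyphenyl)pentyl]-4,4,5,5-tetramethyl-1,3,2-dioxaborolane | CC[C@@H](c1cc(OC)c(OC)cc1OC)[C@H](C)CB1OC(C)(C)C(C)(C)O1
F6 | step 5 | (2S,3R)-2-methyl-3-(2,4,5-trimethoxyphenyl)pentan-1-ol | CC[C@@H](c1cc(OC)c(OC)cc1OC)[C@H](C)CO
F7 | step 5 | (2S,3R)-2-methyl-3-(2,4,5-trimethoxyphenyl)pentanal | CC[C@@H](c1cc(OC)c(OC)cc1OC)[C@H](C)C=O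
F8 | step 5 | 1-bromo-2,4,5-trimethoxybenzene | COc1cc(OC)c(Br)cc1OC
F9 | step 3 | (S)-4,4,5,5-tetramethyl-2-[2-(2,4,5-trimethoxyphenyl)butyl]-1,3,2-dioxaborolane | CC[C@@H](c1cc(OC)c(OC)cc1OC)CB1OC(C)(C)C(C)(C)O1
F10 | step 3 | (S)-2-(2,4,5-trimethoxyphenyl)butan-1-ol | CC[C@@H](c1cc(OC)c(OC)cc1OC)CO
F11 | step 3 | (S)-2-(2,4,5-trimethoxyphenyl)butyl N,N-diisopropylcarbamate | CC[C@@H](c1cc(OC)c(OC)cc1OC)COC(=O)N(C(C)C)C(C)C
F12 | step 3 | methylboronic acid pinacol ester | CB1OC(C)(C)C(C)(C)O1
F13 | step 1 | propyl 2,4,6-triisopropylbenzoate | CCCOC(=O)c1c(C(C)C)cc(C(C)C)cc1C(C)C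
F14 | step 1 | 4,4,5,5-tetramethyl-2-(2,4,5-trimethoxyphenyl)-1,3,2-dioxaborolane | CC1(C)OB(c2cc(OC)c(OC)cc2OC)OC1(C)C
A1 | alternative 1 | open-chain para-phenol (E)-allylic methyl carbonate carrying C8–C11 of 17 | COC(=O)OC/C=C/[C@H](C)[C@H](c1cc(OC)c(OC)cc1OC)[C@@H](C)[C@H](c1cc(OC)c(OC)cc1OC)c1cc(OC)c(O)cc1OC
A2 | alternative 1 | 7-vinyl analogue of 17 | C=C[C@@H]1[C@H](C)[C@H](c2cc(OC)c(OC)cc2OC)[C@@H](C)[C@H](c2cc(OC)c(OC)cc2OC)[C@]12C=C(OC)C(=O)C=C2OC
A3 | alternative 2 | (E)-2,5-dimethoxy-4-(2,4,5-trimethoxybenzylidene)cyclohexa-2,5-dien-1-one | O=C1C=C(OC)/C(=C/c2cc(OC)c(OC)cc2OC)C=C1OC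
A4 | alternative 2 | 1,2,4-trimethoxy-5-(4-methylhepta-2,4-dien-3-yl)benzene, ethyl group outward and terminal methyl group inward | CC/C=C(C)/C(c1cc(OC)c(OC)cc1OC)=C\C
A5 | alternative 2 | 8,9-didehydro analogue of 17 | CC[C@@H]1C(C)=C(c2cc(OC)c(OC)cc2OC)[C@@H](C)[C@H](c2cc(OC)c(OC)cc2OC)[C@]12C=C(OC)C(=O)C=C2OC
A6 | alternative 3 | 1-(2,4,5-trimethoxyphenyl)propan-1-ylium | CC[CH+]c1cc(OC)c(OC)cc1OC
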